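Positions are numbered as in the eremophilanes throughout: ring A is C1–C5 plus C10, ring B is C5–C10, the methyl groups sit on C4 and C5, the isopropenyl group on C7. The target is compound 24.

## Analysis of the target

Compound 24 is a cis-fused decalin in which ring A carries the angelate at C3 and a methyl group at C4, ring B carries the isopropenyl group at C7, the ketone at C8 and the senecioate at C9, and the shared carbon C5 is quaternary. There are six stereocentres (3R,4R,5R,7R,9R,10S). The two methyl groups, H-10, the isopropenyl group and the C9 oxygen lie on one face, and the C3 oxygen lies on the other. In the chair–chair conformer that has the C5 methyl equatorial on ring B, the substituents at C3, C4, C7 and C9 are all equatorial, so the two centres flanking the ketone (C7 and C9) are the thermodynamically preferred epimers. The sensitive groups are the angelate (Z to E isomerisation by nucleophiles, bases, iodine or radicals), the β,γ-unsaturated ketone (base moves the double bond into conjugation and epimerises C7) and the α-acyloxy ketone (enolisation, acyl shift). The difficulty lies in the contiguous C3–C4–C5–C10 array with its quaternary centre, in placing two different unsaturated esters on two secondary alcohols, and in ordering the chemistry around the ketone. The strategy rests on ring B: drawn as a 4,4-disubstituted cyclohexa-2,5-dienone with its carbonyl at C8, it makes C5 a prochiral carbon between two equivalent enone arms. Bonding C1 of a side chain on C5 to C10, the β-carbon of one arm, closes ring A, sets C5 and C10 together and leaves the other arm (C6=C7–C8=O) as the handle for C7 and C9.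

## Retrosynthetic reasoning

**24 from 23.** The C7 centre sits between a ketone and an alkene and is the most fragile element, so it is made last. Removing H from C6 and C7 leads to the cross-conjugated dienone 23. The forward step is a hydride conjugate addition to C6 followed by kinetic protonation of the dienolate at C7, under neutral conditions and with no later step that could move the double bond.

**23 from 22 and 21.** The C3–O acyl bond is cut next. The angelate would not survive enolate chemistry, iodine or alkene reduction, so it is attached only after all of these, to alcohol 22, which comes from silyl ether 21.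

**21 from 20, 19 and 18.** The C7–isopropenyl bond is cut to the α-iodoenone 20, which a cross-coupling turns into 21. Before that coupling, the C1=C2 alkene left by the ring closure must be saturated. This is placed at the iodoenone stage (20 from 19): once C7 carries iodine, the ring B alkene is trisubstituted and the ring A alkene is the only unhindered, non-polar double bond. Iodoenone 19 comes from enone 18 by α-iodination.

**18 from 17 and 15.** The C9–O bond is cut. Enone 15 can only be deprotonated at C9, because the γ-position C5 is quaternary, so an enolate hydroxylation gives 17 regiospecifically, and acylation gives 18. This must precede the iodination, since an enolate and an α-iodoenone do not tolerate each other.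

**15 from 14.** The key disconnection is C1–C10. It opens ring A to dienone 14, in which C5 is no longer a stereocentre and C3 and C4 are the only ones. The forward reaction must add the alkenyl carbon C1 to one of two enone arms, reduce the resulting metal enolate and leave the other arm intact. A bond elsewhere in ring A would not make use of the symmetry of the dienone.

**14 from 13 and 12.** The Z-iodoalkene is traced through iodoalkyne 13 to silylalkyne 12, because the alkyne is inert during the construction of ring B and syn semi-reduction gives the Z geometry that the ring closure needs.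

**12 from 11, and 11 from 7 and 8.** Ring B is cut at C5–C6 and C9–C10. Dienone 12 comes from enone 11 by dehydrogenation, and 11 from the α-branched aldehyde 7 and enone 8 by a Michael–aldol annulation, which builds the quaternary carbon without any need for stereocontrol at C5.

**7 from 6, 5 and 4.** The aldehyde carbon is removed: 7 comes from enol ether 6 and that from methyl ketone 5 by a one-carbon olefination. Ketone 5 is the Wacker product of the terminal alkene 4.

**4 from 3, and 3 from 1 and 2.** The C3–C4 bond is cut last. A syn-selective, catalyst-controlled crotylboration of ynal 1 with Z-boronate 2 sets both stereocentres of 3 in one step, and silylation gives 4.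

## Alternatives that were turned down

**Alternative 1:** Intramolecular Diels–Alder reaction closing both rings. The bonds C1–C2 and C5–C10 are cut, giving an acyclic trienone in which a vinyl ketone (C1=C10, carbonyl at C9) is linked through C8, C7 and C6 to a 2-silyloxydiene spanning C2–C5. The forward step is the cycloaddition to the cis-fused adduct A1.
- For it: two rings and two C–C bonds form at once, the quaternary carbon is made by a thermal process, and the isopropenyl group is in place from the start. On convergence and on C7 it is stronger than the chosen route.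
- Against it: the diene terminus C5 is fully substituted, which slows the reaction and demands a geometrically defined tetrasubstituted diene. C3 and C4 emerge as an enol ether, so both centres must be set later by protonation and ketone reduction under substrate control. The oxygen pattern arrives transposed (ketone at C9, ether at C8) and has to be exchanged next to the epimerisable C7. Facial control depends on two centres in a flexible tether.
- Comparison: the chosen route fixes C3 and C4 at the outset by a reagent-controlled step, delivers the carbonyl at C8 directly and concentrates the uncertainty in one ring closure.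

**Alternative 2:** Carbonyl-ene closure of ring B. The C7–C8 bond is cut, giving a ring A cyclohexane that carries a prenyl group on C5 and an α-alkoxy aldehyde chain (C9, C8) on C10. Under a chelating aluminium Lewis acid the aldehyde reacts with the prenyl alkene through a chair-like transition state to give A2, with the isopropenyl group trans to the new C8 alcohol.
- For it: the isopropenyl group and the C7 centre are created together and with predictable relative configuration, where the chosen route needs iodination, coupling, conjugate reduction and a kinetic protonation. On this point the alternative is clearly better.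
- Against it: the precursor is already a cyclohexane with four contiguous stereocentres including the quaternary C5, so the hardest part of the molecule is moved into the precursor synthesis without a step that solves it. The α-alkoxy aldehyde can epimerise at C9, and the C8 alcohol must afterwards be oxidised between two epimerisable centres.
- Comparison: the chosen route makes C5 and C10 in one catalytic step from a flat ring and is shorter overall.

**Alternative 3:** Quinone Diels–Alder reaction building ring A on ring B. The bonds C4–C5 and C1–C10 are cut, giving quinone A4 and a 2-silyloxy-1,3-pentadiene. Under a chiral Lewis acid the diene adds to the methyl-bearing double bond of A4 to give the cis-fused endo adduct A3.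
- For it: this is the shortest way to the bicyclic core, the cis fusion and the quaternary carbon follow from the endo rule, and catalytic asymmetric quinone cycloadditions are an established reaction class. In step economy to the skeleton it beats the chosen route.
- Against it: the C4 methyl group comes out with the wrong configuration and would have to be corrected through the C3 ketone enolate with an uncertain equilibrium. Ring B arrives with a surplus carbonyl at C6 next to the quaternary carbon, which must be removed, and with C8 and C9 oxygens that need to be differentiated. The isopropenyl group still has to be introduced.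
- Comparison: the chosen route is longer up to the bicycle but reaches it with C3 and C4 correct, no surplus oxygen and an enone placed where C7 and C9 need it.

Key step: step 10

Assumption: (S)-TRIP in step 1 is taken to be the catalyst antipode that gives the drawn configurations; if the sense of induction is the opposite, the mirror-image catalyst is used with the conditions otherwise unchanged. In step 10 the BINAP antipode that furnishes the drawn configurations is the one used.

## Route

Step 1
Reactants: 1 3-(trimethylsilyl)prop-2-ynal; 2 (Z)-crotylboronic acid pinacol ester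
Product: 3 (3S,4R)-4-methyl-1-(trimethylsilyl)hex-5-en-1-yn-3-ol (3,4-syn)
Conditions: (S)-TRIP [(S)-3,3′-bis(2,4,6-triisopropylphenyl)-1,1′-binaphthyl-2,2′-diyl hydrogen phosphate] (5 mol %), 4 Å MS, PhMe, −30 °C
Reagents that add atoms: none
Why: Chiral-phosphoric-acid-catalysed crotylboration through a closed chair transition state; the Z-boronate places its methyl group axial, which gives the 3,4-syn relationship, and the phosphate bound to the formyl hydrogen and a boronate oxygen should expose the Si face of the ynal, setting C3 (S) and C4 (R).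

Step 2
Reactants: 3 (3S,4R)-4-methyl-1-(trimethylsilyl)hex-5-en-1-yn-3-ol
Product: 4 tert-butyldimethyl{[(3S,4R)-4-methyl-1-(trimethylsilyl)hex-5-en-1-yn-3-yl]oxy}silane
Conditions: TBSCl, imidazole, DMF, rt
Reagents that add atoms: tert-butyldimethylsilyl chloride, CC(C)(C)[Si](C)(C)Cl
Why: Standard silylation of a secondary propargylic alcohol; the ether protects C3 through the carbonyl chemistry that follows and prevents retro-aldol cleavage at the ketone stage.

Step 3
Reactants: 4 tert-butyldimethyl{[(3S,4R)-4-methyl-1-(trimethylsilyl)hex-5-en-1-yn-3-yl]oxy}silane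
Product: 5 (3S,4S)-4-[(tert-butyldimethylsilyl)oxy]-3-methyl-6-(trimethylsilyl)hex-5-yn-2-one
Conditions: PdCl2 (10 mol %), p-benzoquinone, DMF/H2O (7:1), rt
Reagents that add atoms: water, O
Why: Tsuji–Wacker oxidation with Markovnikov hydroxypalladation of the terminal alkene; benzoquinone as reoxidant avoids copper salts that could attack the alkynylsilane, and the near-neutral medium should leave the new α-stereocentre (C4) unenolised.

Step 4
Reactants: 5 (3S,4S)-4-[(tert-butyldimethylsilyl)oxy]-3-methyl-6-(trimethylsilyl)hex-5-yn-2-one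
Product: 6 (3S,4R)-3-[(tert-butyldimethylsilyl)oxy]-6-methoxy-4,5-dimethyl-1-(trimethylsilyl)hex-5-en-1-yne (E/Z mixture)
Conditions: Ph3P(CH2OMe)Cl, NaN(SiMe3)2, THF, 0 °C; then 5, −78 °C → rt
Reagents that add atoms: (methoxymethyl)triphenylphosphonium chloride, COC[P+](c1ccccc1)(c1ccccc1)c1ccccc1.[Cl-]
Why: Wittig methoxymethylenation of a methyl ketone; a slight excess of phosphonium salt over base keeps free amide out of the flask, and at low temperature addition of the ylide should outrun enolisation toward the hindered C4 position.

Step 5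
Reactants: 6 (3S,4R)-3-[(tert-butyldimethylsilyl)oxy]-6-methoxy-4,5-dimethyl-1-(trimethylsilyl)hex-5-en-1-yne
Product: 7 (3R,4S)-4-[(tert-butyldimethylsilyl)oxy]-2,3-dimethyl-6-(trimethylsilyl)hex-5-ynal (both C2 epimers)
Conditions: TsOH·H2O (cat.), acetone/H2O (10:1), rt
Reagents that add atoms: water, O
Why: Acid hydrolysis of an enol ether through the oxocarbenium ion, mild enough for a hindered secondary silyl ether and an alkynylsilane; the new centre at C2 (the future C5) is of no consequence because it becomes the prochiral quaternary carbon.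

Step 6
Reactants: 7 (3R,4S)-4-[(tert-butyldimethylsilyl)oxy]-2,3-dimethyl-6-(trimethylsilyl)hex-5-ynal; 8 but-3-en-2-one
Product: 11 4-[(2R,3S)-3-[(tert-butyldimethylsilyl)oxy]-5-(trimethylsilyl)pent-4-yn-2-yl]-4-methylcyclohex-2-en-1-one (both epimers at the ring carbon), via pyrrolidine enamine 9 (not isolated), via 1,5-keto aldehyde 10 (not isolated)
Conditions: pyrrolidine, K2CO3, PhMe, rt → 60 °C; 8, rt → 60 °C; then AcOH/NaOAc/H2O, 80 °C
Reagents that add atoms: none
Why: Stork enamine Michael addition of an α-branched aldehyde to the enone creates the quaternary carbon, and buffered hydrolysis with intramolecular aldol condensation closes the cyclohexenone (Robinson-type annulation); no base strong enough to cleave the alkynylsilane is used.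

Step 7
Reactants: 11 4-[(2R,3S)-3-[(tert-butyldimethylsilyl)oxy]-5-(trimethylsilyl)pent-4-yn-2-yl]-4-methylcyclohex-2-en-1-one
Product: 12 4-[(2R,3S)-3-[(tert-butyldimethylsilyl)oxy]-5-(trimethylsilyl)pent-4-yn-2-yl]-4-methylcyclohexa-2,5-dien-1-one
Conditions: IBX (3 equiv), DMSO/PhF, 75 °C
Reagents that add atoms: none
Why: Dehydrogenation of the enone at its only enolisable side with 2-iodoxybenzoic acid gives the cross-conjugated dienone; both epimers of 11 converge on one achiral ring, and silyl ether and alkynylsilane tolerate the neutral oxidant.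

Step 8
Reactants: 12 4-[(2R,3S)-3-[(tert-butyldimethylsilyl)oxy]-5-(trimethylsilyl)pent-4-yn-2-yl]-4-methylcyclohexa-2,5-dien-1-one
Product: 13 4-[(2R,3S)-3-[(tert-butyldimethylsilyl)oxy]-5-iodopent-4-yn-2-yl]-4-methylcyclohexa-2,5-dien-1-one
Conditions: NIS, AgNO3 (10 mol %), DMF, rt, dark
Reagents that add atoms: N-iodosuccinimide, O=C1CCC(=O)N1I
Why: Silver-catalysed iododesilylation converts the alkynylsilane directly into the 1-iodoalkyne through a silver acetylide, without a separate desilylation and without base that could add to the dienone.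

Step 9
Reactants: 13 4-[(2R,3S)-3-[(tert-butyldimethylsilyl)oxy]-5-iodopent-4-yn-2-yl]-4-methylcyclohexa-2,5-dien-1-one
Product: 14 4-[(2R,3S,4Z)-3-[(tert-butyldimethylsilyl)oxy]-5-iodopent-4-en-2-yl]-4-methylcyclohexa-2,5-dien-1-one
Conditions: KO2CN=NCO2K, AcOH, pyridine/MeOH, rt
Reagents that add atoms: none
Why: Diimide semi-reduction of a 1-iodoalkyne; concerted syn delivery of two hydrogens gives the Z-iodoalkene, and the dienone double bonds, which are electron-poor and flank a quaternary carbon, should react more slowly than the alkyne.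

Step 10
Reactants: 14 4-[(2R,3S,4Z)-3-[(tert-butyldimethylsilyl)oxy]-5-iodopent-4-en-2-yl]-4-methylcyclohexa-2,5-dien-1-one
Product: 15 (4aS,5R,6R,8aS)-6-[(tert-butyldimethylsilyl)oxy]-4a,5-dimethyl-4a,5,6,8a-tetrahydronaphthalen-2(1H)-one (cis-fused; ring A 1-ene, ring B 6-en-8-one)
Conditions: Pd(OAc)2 (10 mol %), BINAP (15 mol %, the enantiomer that delivers enone 15), HCO2Na (1.5 equiv), DMF, 60 °C
Reagents that add atoms: none
Why: Oxidative addition of zerovalent palladium into the C1–I bond with retention gives a (Z)-alkenylpalladium iodide; after iodide dissociation in DMF the cationic bisphosphine complex binds the C9=C10 bond of one enone arm, and syn carbopalladation forms C1–C10 and places palladium on C9 as an enolate. Ring A closes in the 6-exo-trig mode; the closest known reaction types are the asymmetric intramolecular Heck desymmetrisation of prochiral cyclohexadienes to cis-decalins and reductive Heck cyclisations onto cyclohexadienones. The cis fusion is a geometric necessity, because the tether hangs from C5 and can reach C10 only on its own face, so C5 and C10 are created as a pair and only the choice of arm is open. The palladium enolate has no syn β-hydrogen (H-10 is anti, C8 has none) and cannot eliminate; exchange for formate, loss of CO2 and C–H reductive elimination give the C9 methylene and return zerovalent palladium. The arm that leads to 15 corresponds to a half-chair of the forming ring with the C4 methyl axial and the C3 silyloxy group pseudo-axial above the unreacting arm, whereas the other arm corresponds to the diequatorial half-chair; since the axial methyl next to quaternary C5 only trades one gauche contact for another, the bias of the tether is judged small and slightly adverse. The decision is therefore assigned to the BINAP ligand, whose antipodes distinguish the two arms. The step needs arm selection and insertion faster than formate reduction of the alkenylpalladium; the latter is secured by the intramolecular six-membered closure and the small excess of formate, and the C6=C7 enone and the allylic silyl ether are not involved.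

Step 11
Reactants: 15 (4aS,5R,6R,8aS)-6-[(tert-butyldimethylsilyl)oxy]-4a,5-dimethyl-4a,5,6,8a-tetrahydronaphthalen-2(1H)-one
Product: 17 (1R,4aR,5R,6R,8aS)-6-[(tert-butyldimethylsilyl)oxy]-1-hydroxy-4a,5-dimethyl-4a,5,6,8a-tetrahydronaphthalen-2(1H)-one (9β-alcohol), via potassium dienolate 16 (not isolated)
Conditions: KN(SiMe3)2, THF, −78 °C; 2-(phenylsulfonyl)-3-phenyloxaziridine, −78 °C; AcOH quench
Reagents that add atoms: 2-(phenylsulfonyl)-3-phenyloxaziridine, O=S(=O)(c1ccccc1)N1OC1c1ccccc1
Why: Davis hydroxylation of the cross-conjugated enolate, which can only form toward C9 because C5 is quaternary; the oxidant should approach C9 on the convex face of the cis-fused bicycle, syn to H-10 and anti to the C1 branch, giving the 9β-alcohol, and the potassium enolate avoids addition to the sulfonimine by-product.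

Step 12
Reactants: 17 (1R,4aR,5R,6R,8aS)-6-[(tert-butyldimethylsilyl)oxy]-1-hydroxy-4a,5-dimethyl-4a,5,6,8a-tetrahydronaphthalen-2(1H)-one
Product: 18 (1R,4aR,5R,6R,8aS)-6-[(tert-butyldimethylsilyl)oxy]-4a,5-dimethyl-2-oxo-1,2,4a,5,6,8a-hexahydronaphthalen-1-yl 3-methylbut-2-enoate
Conditions: 3-methylbut-2-enoic acid, DCC, DMAP (cat.), CH2Cl2, 0 °C → rt
Reagents that add atoms: 3-methylbut-2-enoic acid, CC(C)=CC(=O)O
Why: Steglich esterification of the α-ketol; carbodiimide activation avoids the acid chloride with amine base, which can deconjugate the senecioyl unit through a vinylketene.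

Step 13
Reactants: 18 (1R,4aR,5R,6R,8aS)-6-[(tert-butyldimethylsilyl)oxy]-4a,5-dimethyl-2-oxo-1,2,4a,5,6,8a-hexahydronaphthalen-1-yl 3-methylbut-2-enoate
Product: 19 (1R,4aR,5R,6R,8aS)-6-[(tert-butyldimethylsilyl)oxy]-3-iodo-4a,5-dimethyl-2-oxo-1,2,4a,5,6,8a-hexahydronaphthalen-1-yl 3-methylbut-2-enoate
Conditions: I2, pyridine/CH2Cl2 (1:1), rt
Reagents that add atoms: iodine, II
Why: Johnson α-iodination of an enone (pyridine conjugate addition, iodination of the enolate, elimination), known for 4,4-disubstituted cyclohexenones; it places the coupling handle on C7 and makes the ring B alkene trisubstituted.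

Step 14
Reactants: 19 (1R,4aR,5R,6R,8aS)-6-[(tert-butyldimethylsilyl)oxy]-3-iodo-4a,5-dimethyl-2-oxo-1,2,4a,5,6,8a-hexahydronaphthalen-1-yl 3-methylbut-2-enoate
Product: 20 (1R,4aR,5R,6R,8aS)-6-[(tert-butyldimethylsilyl)oxy]-3-iodo-4a,5-dimethyl-2-oxo-1,2,4a,5,6,7,8,8a-octahydronaphthalen-1-yl 3-methylbut-2-enoate
Conditions: KO2CN=NCO2K, AcOH, pyridine/MeOH, rt (repeated charges)
Reagents that add atoms: none
Why: Diimide reduces the cis-1,2-disubstituted C1=C2 alkene far faster than the trisubstituted iodoenone and senecioate double bonds and does not cleave C–I bonds, which catalytic hydrogenation would.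

Step 15
Reactants: 20 (1R,4aR,5R,6R,8aS)-6-[(tert-butyldimethylsilyl)oxy]-3-iodo-4a,5-dimethyl-2-oxo-1,2,4a,5,6,7,8,8a-octahydronaphthalen-1-yl 3-methylbut-2-enoate
Product: 21 (1R,4aR,5R,6R,8aS)-6-[(tert-butyldimethylsilyl)oxy]-4a,5-dimethyl-2-oxo-3-(prop-1-en-2-yl)-1,2,4a,5,6,7,8,8a-octahydronaphthalen-1-yl 3-methylbut-2-enoate
Conditions: CH2=C(Me)SnBu3, Pd2(dba)3 (5 mol %), AsPh3 (20 mol %), CuI (10 mol %), NMP, 40 °C
Reagents that add atoms: tributyl(prop-1-en-2-yl)stannane, C=C(C)[Sn](CCCC)(CCCC)CCCC
Why: Stille coupling of an α-iodoenone under neutral conditions; the arsine ligand and the copper co-catalyst accelerate transfer of the branched alkenyl group, and no base is present that could touch the α-acyloxy ketone.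

Step 16
Reactants: 21 (1R,4aR,5R,6R,8aS)-6-[(tert-butyldimethylsilyl)oxy]-4a,5-dimethyl-2-oxo-3-(prop-1-en-2-yl)-1,2,4a,5,6,7,8,8a-octahydronaphthalen-1-yl 3-methylbut-2-enoate
Product: 22 (1R,4aR,5R,6R,8aS)-6-hydroxy-4a,5-dimethyl-2-oxo-3-(prop-1-en-2-yl)-1,2,4a,5,6,7,8,8a-octahydronaphthalen-1-yl 3-methylbut-2-enoate
Conditions: HF·pyridine, THF/pyridine, 0 °C → rt
Reagents that add atoms: none
Why: Buffered fluoride cleavage of the secondary silyl ether; the weakly acidic, non-basic medium should leave the ester, the α-acyloxy ketone and the diene unchanged.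

Step 17
Reactants: 22 (1R,4aR,5R,6R,8aS)-6-hydroxy-4a,5-dimethyl-2-oxo-3-(prop-1-en-2-yl)-1,2,4a,5,6,7,8,8a-octahydronaphthalen-1-yl 3-methylbut-2-enoate
Product: 23 (1R,4aR,5R,6R,8aS)-4a,5-dimethyl-6-{[(2Z)-2-methylbut-2-enoyl]oxy}-2-oxo-3-(prop-1-en-2-yl)-1,2,4a,5,6,7,8,8a-octahydronaphthalen-1-yl 3-methylbut-2-enoate
Conditions: angelic acid, 2,4,6-trichlorobenzoyl chloride, Et3N, PhMe, rt; then 22, 75 °C
Reagents that add atoms: angelic acid [(2Z)-2-methylbut-2-enoic acid], C/C=C(/C)C(=O)O
Why: Yamaguchi-type esterification through the mixed anhydride, run without a nucleophilic catalyst so that the Z geometry of the angeloyl group is kept; at this stage C7 is still sp2, so the amine base has no labile α-centre to epimerise.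

Step 18
Reactants: 23 (1R,4aR,5R,6R,8aS)-4a,5-dimethyl-6-{[(2Z)-2-methylbut-2-enoyl]oxy}-2-oxo-3-(prop-1-en-2-yl)-1,2,4a,5,6,7,8,8a-octahydronaphthalen-1-yl 3-methylbut-2-enoate
Product: 24 (1R,3R,4aR,5R,6R,8aS)-4a,5-dimethyl-6-{[(2Z)-2-methylbut-2-enoyl]oxy}-2-oxo-3-(prop-1-en-2-yl)decahydronaphthalen-1-yl 3-methylbut-2-enoate (target)
Conditions: [(Ph3P)CuH]6 (0.5 equiv), PhH/H2O (degassed), rt
Reagents that add atoms: none
Why: Copper hydride conjugate reduction (Stryker) delivers hydride to C6 of the ketone-activated alkene, which is more electrophilic than the two trisubstituted enoates; the dienolate is protonated kinetically at its α-carbon C7, which keeps the isopropenyl group out of conjugation. Axial protonation on the chair-like enol places the new hydrogen on the α face and the isopropenyl group equatorial (7R), which is also the more stable epimer.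

## Compound list

1 | 3-(trimethylsilyl)prop-2-ynal | C[Si](C)(C)C#CC=O | starting material
2 | (Z)-crotylboronic acid pinacol ester | C/C=C\CB1OC(C)(C)C(C)(C)O1 | starting material
3 | (3S,4R)-4-methyl-1-(trimethylsilyl)hex-5-en-1-yn-3-ol | C[C@@H]([C@H](O)C#C[Si](C)(C)C)C=C | intermediate
4 | tert-butyldimethyl{[(3S,4R)-4-methyl-1-(trimethylsilyl)hex-5-en-1-yn-3-yl]oxy}silane | C[C@@H]([C@H](O[Si](C)(C)C(C)(C)C)C#C[Si](C)(C)C)C=C | intermediate
5 | (3S,4S)-4-[(tert-butyldimethylsilyl)oxy]-3-methyl-6-(trimethylsilyl)hex-5-yn-2-one | C[C@@H]([C@H](O[Si](C)(C)C(C)(C)C)C#C[Si](C)(C)C)C(C)=O | intermediate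
6 | (3S,4R)-3-[(tert-butyldimethylsilyl)oxy]-6-methoxy-4,5-dimethyl-1-(trimethylsilyl)hex-5-en-1-yne (E/Z mixture) | C[C@@H]([C@H](O[Si](C)(C)C(C)(C)C)C#C[Si](C)(C)C)C(C)=COC | intermediate
7 | (3R,4S)-4-[(tert-butyldimethylsilyl)oxy]-2,3-dimethyl-6-(trimethylsilyl)hex-5-ynal (both C2 epimers) | C[C@@H]([C@H](O[Si](C)(C)C(C)(C)C)C#C[Si](C)(C)C)C(C)C=O | intermediate
8 | but-3-en-2-one | CC(=O)C=C | starting material
9 | 1-[(3R,4S)-4-[(tert-butyldimethylsilyl)oxy]-2,3-dimethyl-6-(trimethylsilyl)hex-1-en-5-yn-1-yl]pyrrolidine (formed in the flask, not isolated) | C[C@@H]([C@H](O[Si](C)(C)C(C)(C)C)C#C[Si](C)(C)C)C(C)=CN1CCCC1 | intermediate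
10 | 2-[(2R,3S)-3-[(tert-butyldimethylsilyl)oxy]-5-(trimethylsilyl)pent-4-yn-2-yl]-2-methyl-5-oxohexanal (both C2 epimers; formed in the flask, not isolated) | C[C@@H]([C@H](O[Si](C)(C)C(C)(C)C)C#C[Si](C)(C)C)C(C)(C=O)CCC(C)=O | intermediate
11 | 4-[(2R,3S)-3-[(tert-butyldimethylsilyl)oxy]-5-(trimethylsilyl)pent-4-yn-2-yl]-4-methylcyclohex-2-en-1-one (both ring epimers) | C[C@@H]([C@H](O[Si](C)(C)C(C)(C)C)C#C[Si](C)(C)C)C1(C)CCC(=O)C=C1 | intermediate
12 | 4-[(2R,3S)-3-[(tert-butyldimethylsilyl)oxy]-5-(trimethylsilyl)pent-4-yn-2-yl]-4-methylcyclohexa-2,5-dien-1-one | C[C@@H]([C@H](O[Si](C)(C)C(C)(C)C)C#C[Si](C)(C)C)C1(C)C=CC(=O)C=C1 | intermediate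
13 | 4-[(2R,3S)-3-[(tert-butyldimethylsilyl)oxy]-5-iodopent-4-yn-2-yl]-4-methylcyclohexa-2,5-dien-1-one | C[C@@H]([C@H](O[Si](C)(C)C(C)(C)C)C#CI)C1(C)C=CC(=O)C=C1 | intermediate
14 | 4-[(2R,3S,4Z)-3-[(tert-butyldimethylsilyl)oxy]-5-iodopent-4-en-2-yl]-4-methylcyclohexa-2,5-dien-1-one | C[C@@H]([C@H](O[Si](C)(C)C(C)(C)C)/C=C\I)C1(C)C=CC(=O)C=C1 | intermediate
15 | (4aS,5R,6R,8aS)-6-[(tert-butyldimethylsilyl)oxy]-4a,5-dimethyl-4a,5,6,8a-tetrahydronaphthalen-2(1H)-one | O=C1C=C[C@@]2(C)[C@H](C=C[C@@H](O[Si](C)(C)C(C)(C)C)[C@@H]2C)C1 | intermediate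
16 | potassium dienolate of 15 (O–C8=C9, C6=C7 kept; formed in the flask, not isolated) | [K+].[O-]C1C=C[C@@]2(C)[C@H](C=C[C@@H](O[Si](C)(C)C(C)(C)C)[C@@H]2C)C=1 | intermediate
17 | (1R,4aR,5R,6R,8aS)-6-[(tert-butyldimethylsilyl)oxy]-1-hydroxy-4a,5-dimethyl-4a,5,6,8a-tetrahydronaphthalen-2(1H)-one | O=C1C=C[C@@]2(C)[C@H](C=C[C@@H](O[Si](C)(C)C(C)(C)C)[C@@H]2C)[C@H]1O | intermediate
18 | (1R,4aR,5R,6R,8aS)-6-[(tert-butyldimethylsilyl)oxy]-4a,5-dimethyl-2-oxo-1,2,4a,5,6,8a-hexahydronaphthalen-1-yl 3-methylbut-2-enoate | O=C1C=C[C@@]2(C)[C@H](C=C[C@@H](O[Si](C)(C)C(C)(C)C)[C@@H]2C)[C@H]1OC(=O)C=C(C)C | intermediate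
19 | (1R,4aR,5R,6R,8aS)-6-[(tert-butyldimethylsilyl)oxy]-3-iodo-4a,5-dimethyl-2-oxo-1,2,4a,5,6,8a-hexahydronaphthalen-1-yl 3-methylbut-2-enoate | O=C1C(I)=C[C@@]2(C)[C@H](C=C[C@@H](O[Si](C)(C)C(C)(C)C)[C@@H]2C)[C@H]1OC(=O)C=C(C)C | intermediate
20 | (1R,4aR,5R,6R,8aS)-6-[(tert-butyldimethylsilyl)oxy]-3-iodo-4a,5-dimethyl-2-oxo-1,2,4a,5,6,7,8,8a-octahydronaphthalen-1-yl 3-methylbut-2-enoate | O=C1C(I)=C[C@@]2(C)[C@H](CC[C@@H](O[Si](C)(C)C(C)(C)C)[C@@H]2C)[C@H]1OC(=O)C=C(C)C | intermediate
21 | (1R,4aR,5R,6R,8aS)-6-[(tert-butyldimethylsilyl)oxy]-4a,5-dimethyl-2-oxo-3-(prop-1-en-2-yl)-1,2,4a,5,6,7,8,8a-octahydronaphthalen-1-yl 3-methylbut-2-enoate | O=C1C(C(C)=C)=C[C@@]2(C)[C@H](CC[C@@H](O[Si](C)(C)C(C)(C)C)[C@@H]2C)[C@H]1OC(=O)C=C(C)C | intermediate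
22 | (1R,4aR,5R,6R,8aS)-6-hydroxy-4a,5-dimethyl-2-oxo-3-(prop-1-en-2-yl)-1,2,4a,5,6,7,8,8a-octahydronaphthalen-1-yl 3-methylbut-2-enoate | O=C1C(C(C)=C)=C[C@@]2(C)[C@H](CC[C@@H](O)[C@@H]2C)[C@H]1OC(=O)C=C(C)C | intermediate
23 | (1R,4aR,5R,6R,8aS)-4a,5-dimethyl-6-{[(2Z)-2-methylbut-2-enoyl]oxy}-2-oxo-3-(prop-1-en-2-yl)-1,2,4a,5,6,7,8,8a-octahydronaphthalen-1-yl 3-methylbut-2-enoate | O=C1C(C(C)=C)=C[C@@]2(C)[C@H](CC[C@@H](OC(=O)/C(C)=C\C)[C@@H]2C)[C@H]1OC(=O)C=C(C)C | intermediate
24 | (1R,3R,4aR,5R,6R,8aS)-4a,5-dimethyl-6-{[(2Z)-2-methylbut-2-enoyl]oxy}-2-oxo-3-(prop-1-en-2-yl)decahydronaphthalen-1-yl 3-methylbut-2-enoate | C=C(C)[C@H]1C[C@@]2(C)[C@H](CC[C@@H](OC(=O)/C(C)=C\C)[C@@H]2C)[C@@H](OC(=O)C=C(C)C)C1=O | target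

## Step count and least certain steps

Total step count: 18. Longest linear sequence: 18 steps, from 1 to 24.

**Step 10 (key step).** The most likely failure is closure onto the other enone arm, which gives the diastereomer with C5 and C10 inverted. In the transition state that leads to 15 the C3 silyloxy group is pseudo-axial over the unreacting arm, so the tether slightly prefers the other arm and the ligand must override it. Ligand control may also erode if iodide stays on palladium, and formate may reduce the alkenylpalladium before it inserts.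

The fallback turns the C3 oxygen from a hindrance into a directing group. From 14, cleavage of the silyl ether with HF·pyridine gives 4-[(2R,3S,4Z)-3-hydroxy-5-iodopent-4-en-2-yl]-4-methylcyclohexa-2,5-dien-1-one F1. A hydroxyl-directed reductive Heck cyclisation follows (Pd(OAc)2, one PPh3 per palladium, HCO2Na, DMF/H2O). In the transition state toward the desired arm the free hydroxyl sits next to palladium and can bind it, which is not possible for the other arm. This gives (4aS,5R,6R,8aS)-6-hydroxy-4a,5-dimethyl-4a,5,6,8a-tetrahydronaphthalen-2(1H)-one F2, and silylation (TBSCl, imidazole) returns to 15. The free alcohol of F1 could add to the dienone in an oxa-Michael reaction, so base and temperature are kept low.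

**Step 6.** The Michael addition may stall, because the enamine carbon that becomes quaternary is flanked by the branched C4. The fallback builds the same quaternary carbon by alkylation. From 7, C-allylation of the potassium enolate (KN(SiMe3)2, allyl bromide; any O-allyl enol ether converges by Claisen rearrangement on warming) gives (3R,4S)-4-[(tert-butyldimethylsilyl)oxy]-2,3-dimethyl-2-(prop-2-en-1-yl)-6-(trimethylsilyl)hex-5-ynal F3. Wacker oxidation of its allyl group (PdCl2, p-benzoquinone) gives keto aldehyde 10, isolated in this case, and aldol condensation with pyrrolidinium acetate returns to 11.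

**Step 9.** Diimide may also reduce a dienone double bond, or over-reduce the iodoalkene, before the iodoalkyne is consumed. The fallback moves the semi-reduction ahead of the dehydrogenation. From 11, iododesilylation (NIS, AgNO3) gives 4-[(2R,3S)-3-[(tert-butyldimethylsilyl)oxy]-5-iodopent-4-yn-2-yl]-4-methylcyclohex-2-en-1-one F4. Diimide reduction gives 4-[(2R,3S,4Z)-3-[(tert-butyldimethylsilyl)oxy]-5-iodopent-4-en-2-yl]-4-methylcyclohex-2-en-1-one F5. Dehydrogenation with IBX returns to 14 and also repairs any ring alkene that diimide has saturated.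

**Step 11.** Poor facial selectivity in the attack on the enolate would give the C9 epimer, because the C5 methyl group lies on the same face as the desired approach. The fallback uses inversion at C9. The epimeric alcohol (1S,4aR,5R,6R,8aS)-6-[(tert-butyldimethylsilyl)oxy]-1-hydroxy-4a,5-dimethyl-4a,5,6,8a-tetrahydronaphthalen-2(1H)-one F6 is esterified under Mitsunobu conditions (3-methylbut-2-enoic acid, PPh3, DIAD). Displacement at the carbon next to the carbonyl is favourable and gives 18 directly, so both epimers of the hydroxylation can be carried forward.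

**Step 14.** The reduction of the hindered ring A alkene may be incomplete, and hydrazine formed from diimide may attack the iodoenone. The fallback saturates ring A before iodination. From 18, hydrogenation with H2 and RhCl(PPh3)3 in benzene, which prefers the unconjugated alkene, gives (1R,4aR,5R,6R,8aS)-6-[(tert-butyldimethylsilyl)oxy]-4a,5-dimethyl-2-oxo-1,2,4a,5,6,7,8,8a-octahydronaphthalen-1-yl 3-methylbut-2-enoate F7. α-Iodination (I2, pyridine) then returns to 20.

**Step 18.** Chemoselectivity between the ring enone, whose β-carbon is neopentyl, and the two unsaturated esters may be lost. The dienolate may also be protonated at the isopropenyl terminus, or acyl migration may occur in the copper enolate. The fallback sets C7 before the angelate exists. From 21, the same copper hydride reduction gives (1R,3R,4aR,5R,6R,8aS)-6-[(tert-butyldimethylsilyl)oxy]-4a,5-dimethyl-2-oxo-3-(prop-1-en-2-yl)decahydronaphthalen-1-yl 3-methylbut-2-enoate F8. Cleavage with HF·pyridine gives (1R,3R,4aR,5R,6R,8aS)-6-hydroxy-4a,5-dimethyl-2-oxo-3-(prop-1-en-2-yl)decahydronaphthalen-1-yl 3-methylbut-2-enoate F9, and mixed-anhydride angeloylation returns to 24. The price is that the last step then exposes the β,γ-unsaturated ketone to amine base.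

## Further compounds

F1 | step 10 | 4-[(2R,3S,4Z)-3-hydroxy-5-iodopent-4-en-2-yl]-4-methylcyclohexa-2,5-dien-1-one | C[C@@H]([C@H](O)/C=C\I)C1(C)C=CC(=O)C=C1
F2 | step 10 | (4aS,5R,6R,8aS)-6-hydroxy-4a,5-dimethyl-4a,5,6,8a-tetrahydronaphthalen-2(1H)-one | O=C1C=C[C@@]2(C)[C@H](C=C[C@@H](O)[C@@H]2C)C1
F3 | step 6 | (3R,4S)-4-[(tert-butyldimethylsilyl)oxy]-2,3-dimethyl-2-(prop-2-en-1-yl)-6-(trimethylsilyl)hex-5-ynal | C[C@@H]([C@H](O[Si](C)(C)C(C)(C)C)C#C[Si](C)(C)C)C(C)(CC=C)C=O
F4 | step 9 | 4-[(2R,3S)-3-[(tert-butyldimethylsilyl)oxy]-5-iodopent-4-yn-2-yl]-4-methylcyclohex-2-en-1-one | C[C@@H]([C@H](O[Si](C)(C)C(C)(C)C)C#CI)C1(C)CCC(=O)C=C1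
F5 | step 9 | 4-[(2R,3S,4Z)-3-[(tert-butyldimethylsilyl)oxy]-5-iodopent-4-en-2-yl]-4-methylcyclohex-2-en-1-one | C[C@@H]([C@H](O[Si](C)(C)C(C)(C)C)/C=C\I)C1(C)CCC(=O)C=C1
F6 | step 11 | (1S,4aR,5R,6R,8aS)-6-[(tert-butyldimethylsilyl)oxy]-1-hydroxy-4a,5-dimethyl-4a,5,6,8a-tetrahydronaphthalen-2(1H)-one | O=C1C=C[C@@]2(C)[C@H](C=C[C@@H](O[Si](C)(C)C(C)(C)C)[C@@H]2C)[C@@H]1O
F7 | step 14 | (1R,4aR,5R,6R,8aS)-6-[(tert-butyldimethylsilyl)oxy]-4a,5-dimethyl-2-oxo-1,2,4a,5,6,7,8,8a-octahydronaphthalen-1-yl 3-methylbut-2-enoate | O=C1C=C[C@@]2(C)[C@H](CC[C@@H](O[Si](C)(C)C(C)(C)C)[C@@H]2C)[C@H]1OC(=O)C=C(C)C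
F8 | step 18 | (1R,3R,4aR,5R,6R,8aS)-6-[(tert-butyldimethylsilyl)oxy]-4a,5-dimethyl-2-oxo-3-(prop-1-en-2-yl)decahydronaphthalen-1-yl 3-methylbut-2-enoate | C=C(C)[C@H]1C[C@@]2(C)[C@H](CC[C@@H](O[Si](C)(C)C(C)(C)C)[C@@H]2C)[C@@H](OC(=O)C=C(C)C)C1=O
F9 | step 18 | (1R,3R,4aR,5R,6R,8aS)-6-hydroxy-4a,5-dimethyl-2-oxo-3-(prop-1-en-2-yl)decahydronaphthalen-1-yl 3-methylbut-2-enoate | C=C(C)[C@H]1C[C@@]2(C)[C@H](CC[C@@H](O)[C@@H]2C)[C@@H](OC(=O)C=C(C)C)C1=O
A1 | alternative 1 | cis-fused Diels–Alder adduct with the C3 silyl enol ether, C7 isopropenyl group, C8 4-methoxybenzyl ether and C9 ketone | C=C(C)[C@H]1C[C@@]2(C)[C@H](CCC(O[Si](C)(C)C(C)(C)C)=C2C)C(=O)[C@@H]1OCc1ccc(OC)cc1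
A2 | alternative 2 | cis-decalin from the ene closure with the C8 alcohol trans to the C7 isopropenyl group and the C9 4-methoxybenzyl ether | C=C(C)[C@H]1C[C@@]2(C)[C@H](CC[C@@H](O[Si](C)(C)C(C)(C)C)[C@@H]2C)[C@@H](OCc3ccc(OC)cc3)[C@@H]1O
A3 | alternative 3 | cis-fused endo quinone adduct with the C3 silyl enol ether (C4 epimeric) | COC1=CC(=O)[C@@]2(C)[C@H](CC=C(O[Si](C)(C)C(C)(C)C)[C@H]2C)C1=O
A4 | alternative 3 | 2-methoxy-5-methylcyclohexa-2,5-diene-1,4-dione | COC1=CC(=O)C(C)=CC1=O
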